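The oxolane ring (O1, C3, C4, C5, C6) is disconnected at C5–C6, exploiting the unsubstituted C5 methylene between the chlorinated C4 and the ring carbon C6: both C–O bonds of O1 are laid down beforehand in an enol acetal. A Petasis–Ferrier rearrangement of a 4-methylene-1,3-dioxolane then forms the C5–C6 bond, closes the ring, sets C6 and unveils a C4 ketone as the handle for chlorine. The precursor joins two halves made from one enantiomer of 2-methylglycidol: a 2-methylglyceric acid (C2–C4) and a 2-silyloxy-3-chloro aldehyde (C6–C8), the latter a latent epoxide free of competing acetals.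

Key step: step 9

Remark: atoms are numbered along the chain from C1 (CHBr) to C8 (CH2Cl) with the ring oxygen as O1; compounds 12 and 13 are carried as both epimers at the acetal carbon, which step 9 erases.

Step 1
Reactants: 1 methallyl alcohol (2-methylprop-2-en-1-ol)
Product: 2 (R)-2-methylglycidol, (2R)-(2-methyloxiran-2-yl)methanol
Conditions: Ti(OiPr)4 (5 mol%), D-(−)-diisopropyl tartrate (6 mol%), t-BuOOH, 4 Å MS, CH2Cl2, −20 °C
Reagents that add atoms: tert-butyl hydroperoxide, CC(C)(C)OO
Why: Sharpless asymmetric epoxidation, in which the titanium tartrate catalyst binds the allylic alcohol and delivers the peroxide oxygen to one alkene face, the D-(−)-tartrate ester giving the (R)-epoxide and thereby the quaternary stereocentre that later becomes C3 in one half and C7 in the other.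

Step 2
Reactants: 2 (R)-2-methylglycidol
Product: 4 (2S)-2,3-dihydroxy-2-methylpropanoic acid, via (S)-2-methylglycidic acid 3 (not isolated)
Conditions: RuCl3 (2 mol%), NaIO4, CCl4/MeCN/H2O, rt; then NaOH (aq), 60 °C; H+ resin work-up
Reagents that add atoms: sodium periodate, [Na+].[O-]I(=O)(=O)=O; water, O
Why: RuO4-catalysed oxidation of the primary alcohol to the acid followed by SN2 opening of the glycidate by hydroxide at the unhindered CH2, so the C–O bond at the stereocentre is never broken and its configuration is retained (the descriptor becomes S only through the priority change).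

Step 3
Reactants: 4 (2S)-2,3-dihydroxy-2-methylpropanoic acid
Product: 6 (2S)-3-[(tert-butyldiphenylsilyl)oxy]-2-hydroxy-2-methylpropanoic acid, via silyl ester 5 (not isolated)
Conditions: TBDPSCl (2.2 equiv), imidazole, DMF, rt; then K2CO3, MeOH/H2O, rt; work-up at pH 4
Reagents that add atoms: tert-butyl(chloro)diphenylsilane, CC(C)(C)[Si](Cl)(c1ccccc1)c1ccccc1
Why: Silyl ether formation at the primary hydroxyl (the tertiary hydroxyl is too hindered) with concomitant silyl ester formation, the labile silyl ester then being removed by mild methanolysis without touching the stereocentre.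

Step 4
Reactants: 2 (R)-2-methylglycidol
Product: 7 (2R)-3-chloro-2-methylpropane-1,2-diol
Conditions: LiCl, AcOH, THF, rt
Reagents that add atoms: lithium chloride, [Li+].[Cl-]
Why: Halohydrin formation by SN2 attack of chloride at the primary epoxide carbon, which leaves the C–O bond and the configuration of the quaternary centre intact.

Step 5
Reactants: 7 (2R)-3-chloro-2-methylpropane-1,2-diol
Product: 9 (2R)-2-[(tert-butyldimethylsilyl)oxy]-1-chloro-2-methyl-3-[(triethylsilyl)oxy]propane, via mono(triethylsilyl) ether 8 (not isolated)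
Conditions: TESCl (1.05 equiv), Et3N, DMAP (cat.), CH2Cl2, −20 °C; then 2,6-lutidine, TBSOTf, 0 °C → rt
Reagents that add atoms: chlorotriethylsilane, CC[Si](Cl)(CC)CC; tert-butyldimethylsilyl triflate, CC(C)(C)[Si](C)(C)OS(=O)(=O)C(F)(F)F
Why: Sequential silylation in which the primary hydroxyl reacts with the silyl chloride and the tertiary hydroxyl needs the silyl triflate, the weak amine bases being unable to close the chlorohydrin to an epoxide.

Step 6
Reactants: 9 (2R)-2-[(tert-butyldimethylsilyl)oxy]-1-chloro-2-methyl-3-[(triethylsilyl)oxy]propane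
Product: 10 (2R)-2-[(tert-butyldimethylsilyl)oxy]-3-chloro-2-methylpropanal
Conditions: (COCl)2, DMSO, CH2Cl2, −78 → −30 °C; Et3N, −78 °C → rt
Reagents that add atoms: none
Why: Swern oxidation run directly on the primary triethylsilyl ether, which the chlorosulfonium reagent cleaves and oxidises to the aldehyde while the hindered tertiary silyl ether is inert, the product having no α-hydrogen and therefore no way to epimerise.

Step 7
Reactants: 6 (2S)-3-[(tert-butyldiphenylsilyl)oxy]-2-hydroxy-2-methylpropanoic acid; 10 (2R)-2-[(tert-butyldimethylsilyl)oxy]-3-chloro-2-methylpropanal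
Product: 12 (5S)-2-{(2R)-2-[(tert-butyldimethylsilyl)oxy]-1-chloropropan-2-yl}-5-{[(tert-butyldiphenylsilyl)oxy]methyl}-5-methyl-1,3-dioxolan-4-one (both C2 epimers), via bis(trimethylsilyl) derivative 11 (not isolated)
Conditions: 6, HMDS, THF, 65 °C, evaporation; then 10, TMSOTf (10 mol%), CH2Cl2, −78 °C
Reagents that add atoms: none
Why: Silyl-triflate-catalysed acetalisation of the aldehyde by the bis-silylated α-hydroxy acid (1,3-dioxolan-4-one formation) under aprotic conditions that spare the silyl ethers, the new acetal centre C6 forming as a mixture that is immaterial because step 9 erases it.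

Step 8
Reactants: 12 dioxolanone (both C2 epimers)
Product: 13 (5S)-2-{(2R)-2-[(tert-butyldimethylsilyl)oxy]-1-chloropropan-2-yl}-5-{[(tert-butyldiphenylsilyl)oxy]methyl}-5-methyl-4-methylidene-1,3-dioxolane (both C2 epimers)
Conditions: Cp2TiMe2 (2.5 equiv), toluene, 65 °C, dark
Reagents that add atoms: dimethyltitanocene, C[Ti](C)(C1C=CC=C1)C1C=CC=C1
Why: Petasis methylenation of the only carbonyl group (the lactone) through Cp2Ti=CH2 installs C5 as the enol-acetal methylene under neutral conditions that tolerate silyl ethers and the alkyl chloride and touch no stereocentre.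

Step 9
Reactants: 13 4-methylidene-1,3-dioxolane (both C2 epimers)
Product: 14 (2S,5S)-5-{(2R)-2-[(tert-butyldimethylsilyl)oxy]-1-chloropropan-2-yl}-2-{[(tert-butyldiphenylsilyl)oxy]methyl}-2-methyloxolan-3-one
Conditions: Me2AlCl (2 equiv), CH2Cl2, −78 → −20 °C
Reagents that add atoms: none
Why: Me2AlCl coordinates the enol-ether oxygen of the acetal and cleaves its bond to C6, leaving an (E)-configured O1=C6 oxocarbenium ion tethered through C3 to a C4 aluminium enolate, whose carbon C5 then adds to C6 and regenerates the C4 carbonyl. The closest known reaction type is the Petasis–Ferrier rearrangement of 4-methylene-1,3-dioxolanes to tetrahydrofuran-3-ones. The oxolane ring (O1, C3, C4, C5, C6) closes in a 5-(enolendo)-endo-trig mode, accessible here because the electrophile is a cationic C=O unit. C6 is the one new stereocentre and is controlled by the fixed quaternary centre C3, since ionisation erases the acetal centre and both epimers of 13 converge. The step needs the C7 substituent to end cis to the C3 silyloxymethyl arm: in the envelope transition state the C7 group of the (E)-oxocarbenium ion is pseudo-equatorial, and the larger CH2OTBDPS arm rather than CH3 should take the pseudo-equatorial site at C3, which puts the two on the same ring face. Chemoselectivity is secured because the substrate carries no other acetal and only bulky, weakly basic silyl ethers, so the oxygens on C2 and C7 neither trap the oxocarbenium ion nor divert the Lewis acid.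

Step 10
Reactants: 14 oxolan-3-one
Product: 15 (2S,5S)-5-{(2R)-2-[(tert-butyldimethylsilyl)oxy]-1-chloropropan-2-yl}-2-(hydroxymethyl)-2-methyloxolan-3-one
Conditions: TBAF (1.5 equiv), AcOH (1.5 equiv), THF, 0 °C → rt
Reagents that add atoms: none
Why: Fluoride-mediated desilylation of the primary silyl ether, which should be much faster than attack at the hindered tertiary TBS ether, with the acetic acid buffer suppressing retro-aldol and retro-oxa-Michael reactions of the β-oxygenated ketone.

Step 11
Reactants: 15 β-hydroxy ketone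
Product: 16 (2S,3R,5S)-5-{(2R)-2-[(tert-butyldimethylsilyl)oxy]-1-chloropropan-2-yl}-2-(hydroxymethyl)-2-methyloxolan-3-ol
Conditions: Me4NBH(OAc)3, MeCN/AcOH, −30 °C
Reagents that add atoms: none
Why: Evans–Saksena hydroxyl-directed reduction, in which the C2 hydroxyl exchanges onto boron and hydride is delivered intramolecularly to the C4 carbonyl from the face bearing the CH2OH arm, so the new C4 hydroxyl ends trans to that arm and cis to the C3 methyl (4R).

Step 12
Reactants: 16 diol
Product: 17 (2R,3R,5S)-5-{(2R)-2-[(tert-butyldimethylsilyl)oxy]-1-chloropropan-2-yl}-3-hydroxy-2-methyloxolane-2-carbaldehyde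
Conditions: TEMPO (10 mol%), PhI(OAc)2, CH2Cl2, rt
Reagents that add atoms: none
Why: Oxoammonium (TEMPO) oxidation, which is selective for the primary over the hindered secondary alcohol and gives an aldehyde whose quaternary α-carbon cannot epimerise.

Step 13
Reactants: 17 hydroxy aldehyde
Product: 18 (2S,3R,5S)-2-[(E)-2-bromoethenyl]-5-{(2R)-2-[(tert-butyldimethylsilyl)oxy]-1-chloropropan-2-yl}-2-methyloxolan-3-ol
Conditions: CrBr2 (excess), CHBr3, THF, 0 °C → rt
Reagents that add atoms: bromoform, BrC(Br)Br
Why: Takai olefination, in which the geminal dichromium species from bromoform adds to the aldehyde and eliminates to the (E)-bromoalkene (C1=C2), the bromide salt of divalent chromium avoiding halide exchange to a chloroalkene and the free hydroxyl being tolerated.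

Step 14
Reactants: 18 bromovinyl alcohol
Product: 19 (2S,3S,5S)-2-[(E)-2-bromoethenyl]-5-{(2R)-2-[(tert-butyldimethylsilyl)oxy]-1-chloropropan-2-yl}-3-chloro-2-methyloxolane
Conditions: P(n-Oct)3, CCl4, toluene, 60 °C
Reagents that add atoms: tetrachloromethane, ClC(Cl)(Cl)Cl
Why: Appel-type chlorination, in which chloride displaces the alkoxyphosphonium group at C4 by SN2 with inversion and so turns the 4R alcohol into the 4S chloride cis to the bromovinyl and C6 substituents, the non-ionising conditions being chosen to avoid a 1,2-shift from the adjacent quaternary C3.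

Step 15
Reactants: 19 silyl-protected chlorohydrin
Product: 21 (2S,3S,5S)-2-[(E)-2-bromoethenyl]-3-chloro-2-methyl-5-[(2S)-2-methyloxiran-2-yl]oxolane, via chlorohydrin 20 (not isolated)
Conditions: HF (48% aq), MeCN, rt; then K2CO3, MeOH, 0 °C → rt
Reagents that add atoms: none
Why: Acidic desilylation of the tertiary silyl ether followed by base-induced Williamson closure (3-exo-tet) of the chlorohydrin, in which the C7–O bond is kept and the epoxide therefore retains the C7 configuration.

Step 16
Reactants: 21 epoxide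
Product: 22 (2R)-2-bromo-2-{(2S,4S,5S)-5-[(E)-2-bromoethenyl]-4-chloro-5-methyloxolan-2-yl}propan-1-ol
Conditions: HBr (anhydrous, 1.2 equiv), CH2Cl2, −78 → −20 °C
Reagents that add atoms: hydrogen bromide, Br
Why: Acid-mediated epoxide opening (bromohydrin formation), in which bromide attacks the protonated oxirane at the tertiary carbon C7 from the rear in a borderline SN2 process that inverts C7 and gives the configuration the target needs there; material in which bromide entered at C8 would be re-closed to 21 with base and resubmitted.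

Step 17
Reactants: 22 bromohydrin
Product: 23 (2S,3S,5S)-2-[(E)-2-bromoethenyl]-5-[(2S)-2-bromo-1-chloropropan-2-yl]-3-chloro-2-methyloxolane (target)
Conditions: PPh3, CCl4, 40–50 °C
Reagents that add atoms: tetrachloromethane, ClC(Cl)(Cl)Cl
Why: Appel chlorination of the primary alcohol, in which the chloride of the alkoxyphosphonium ion pair should attack C8 in the non-polar medium, and even if the neighbouring bromine assists departure, collapse of the ion pair at C8 restores the C7–Br bond with unchanged configuration.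

Compound list
1 | methallyl alcohol (2-methylprop-2-en-1-ol) | CC(=C)CO | starting material
2 | (R)-2-methylglycidol, (2R)-(2-methyloxiran-2-yl)methanol | OC[C@]1(C)CO1 | intermediate
3 | (2S)-2-methyloxirane-2-carboxylic acid (as sodium salt, not isolated) | OC(=O)[C@]1(C)CO1 | intermediate
4 | (2S)-2,3-dihydroxy-2-methylpropanoic acid | OC(=O)[C@](C)(CO)O | intermediate
5 | tert-butyldiphenylsilyl (2S)-3-[(tert-butyldiphenylsilyl)oxy]-2-hydroxy-2-methylpropanoate (not isolated) | CC(C)(C)[Si](c1ccccc1)(c1ccccc1)OC(=O)[C@](C)(CO[Si](c2ccccc2)(c2ccccc2)C(C)(C)C)O | intermediate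
6 | (2S)-3-[(tert-butyldiphenylsilyl)oxy]-2-hydroxy-2-methylpropanoic acid | OC(=O)[C@](C)(CO[Si](c1ccccc1)(c1ccccc1)C(C)(C)C)O | intermediate
7 | (2R)-3-chloro-2-methylpropane-1,2-diol | C[C@](O)(CCl)CO | intermediate
8 | (2R)-1-chloro-2-methyl-3-[(triethylsilyl)oxy]propan-2-ol (not isolated) | C[C@](O)(CCl)CO[Si](CC)(CC)CC | intermediate
9 | (2R)-2-[(tert-butyldimethylsilyl)oxy]-1-chloro-2-methyl-3-[(triethylsilyl)oxy]propane | C[C@](O[Si](C)(C)C(C)(C)C)(CCl)CO[Si](CC)(CC)CC | intermediate
10 | (2R)-2-[(tert-butyldimethylsilyl)oxy]-3-chloro-2-methylpropanal | C[C@](O[Si](C)(C)C(C)(C)C)(CCl)C=O | intermediate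
11 | trimethylsilyl (2S)-3-[(tert-butyldiphenylsilyl)oxy]-2-methyl-2-[(trimethylsilyl)oxy]propanoate (not isolated) | C[Si](C)(C)OC(=O)[C@](C)(CO[Si](c1ccccc1)(c1ccccc1)C(C)(C)C)O[Si](C)(C)C | intermediate
12 | (5S)-2-{(2R)-2-[(tert-butyldimethylsilyl)oxy]-1-chloropropan-2-yl}-5-{[(tert-butyldiphenylsilyl)oxy]methyl}-5-methyl-1,3-dioxolan-4-one (both C2 epimers) | C[C@](O[Si](C)(C)C(C)(C)C)(CCl)C1OC(=O)[C@](C)(CO[Si](c2ccccc2)(c2ccccc2)C(C)(C)C)O1 | intermediate
13 | (5S)-2-{(2R)-2-[(tert-butyldimethylsilyl)oxy]-1-chloropropan-2-yl}-5-{[(tert-butyldiphenylsilyl)oxy]methyl}-5-methyl-4-methylidene-1,3-dioxolane (both C2 epimers) | C[C@](O[Si](C)(C)C(C)(C)C)(CCl)C1OC(=C)[C@](C)(CO[Si](c2ccccc2)(c2ccccc2)C(C)(C)C)O1 | intermediate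
14 | (2S,5S)-5-{(2R)-2-[(tert-butyldimethylsilyl)oxy]-1-chloropropan-2-yl}-2-{[(tert-butyldiphenylsilyl)oxy]methyl}-2-methyloxolan-3-one | C[C@](O[Si](C)(C)C(C)(C)C)(CCl)[C@@H]1CC(=O)[C@](C)(CO[Si](c2ccccc2)(c2ccccc2)C(C)(C)C)O1 | intermediate
15 | (2S,5S)-5-{(2R)-2-[(tert-butyldimethylsilyl)oxy]-1-chloropropan-2-yl}-2-(hydroxymethyl)-2-methyloxolan-3-one | C[C@](O[Si](C)(C)C(C)(C)C)(CCl)[C@@H]1CC(=O)[C@](C)(CO)O1 | intermediate
16 | (2S,3R,5S)-5-{(2R)-2-[(tert-butyldimethylsilyl)oxy]-1-chloropropan-2-yl}-2-(hydroxymethyl)-2-methyloxolan-3-ol | C[C@](O[Si](C)(C)C(C)(C)C)(CCl)[C@@H]1C[C@@H](O)[C@](C)(CO)O1 | intermediate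
17 | (2R,3R,5S)-5-{(2R)-2-[(tert-butyldimethylsilyl)oxy]-1-chloropropan-2-yl}-3-hydroxy-2-methyloxolane-2-carbaldehyde | C[C@](O[Si](C)(C)C(C)(C)C)(CCl)[C@@H]1C[C@@H](O)[C@](C)(C=O)O1 | intermediate
18 | (2S,3R,5S)-2-[(E)-2-bromoethenyl]-5-{(2R)-2-[(tert-butyldimethylsilyl)oxy]-1-chloropropan-2-yl}-2-methyloxolan-3-ol | C[C@](O[Si](C)(C)C(C)(C)C)(CCl)[C@@H]1C[C@@H](O)[C@](C)(/C=C/Br)O1 | intermediate
19 | (2S,3S,5S)-2-[(E)-2-bromoethenyl]-5-{(2R)-2-[(tert-butyldimethylsilyl)oxy]-1-chloropropan-2-yl}-3-chloro-2-methyloxolane | C[C@](O[Si](C)(C)C(C)(C)C)(CCl)[C@@H]1C[C@H](Cl)[C@](C)(/C=C/Br)O1 | intermediate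
20 | (2R)-2-{(2S,4S,5S)-5-[(E)-2-bromoethenyl]-4-chloro-5-methyloxolan-2-yl}-1-chloropropan-2-ol (not isolated) | C[C@](O)(CCl)[C@@H]1C[C@H](Cl)[C@](C)(/C=C/Br)O1 | intermediate
21 | (2S,3S,5S)-2-[(E)-2-bromoethenyl]-3-chloro-2-methyl-5-[(2S)-2-methyloxiran-2-yl]oxolane | C[C@]1(CO1)[C@@H]2C[C@H](Cl)[C@](C)(/C=C/Br)O2 | intermediate
22 | (2R)-2-bromo-2-{(2S,4S,5S)-5-[(E)-2-bromoethenyl]-4-chloro-5-methyloxolan-2-yl}propan-1-ol | C[C@@](Br)(CO)[C@@H]1C[C@H](Cl)[C@](C)(/C=C/Br)O1 | intermediate
23 | (2S,3S,5S)-2-[(E)-2-bromoethenyl]-5-[(2S)-2-bromo-1-chloropropan-2-yl]-3-chloro-2-methyloxolane | C[C@@](Br)(CCl)[C@@H]1C[C@H](Cl)[C@](C)(/C=C/Br)O1 | target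

Total step count: 17. Longest linear sequence: 15 steps (steps 1 and 4 to 17).

Steps most likely to fail

Step 9 (key step). The acetal may ionise sluggishly because the cationic carbon C6 is flanked by the electron-withdrawing oxygen on C7, the Lewis acid may erode the silyl ethers on warming, and the discrimination between CH3 and CH2OTBDPS at C3 may be too weak, so that the C6 epimer forms alongside the wanted ketone. The fallback sets out from acid 6 and aldehyde 10 and returns to the route at 14 by a stepwise aldol and oxa-Michael sequence. Acid 6 is treated with MeLi (3 equiv, THF, −78 → 0 °C) to give the methyl ketone (3S)-4-[(tert-butyldiphenylsilyl)oxy]-3-hydroxy-3-methylbutan-2-one F1. Its dianion (LiHMDS, 2.2 equiv, THF, −78 °C) adds to 10 to give the aldol (2S,6R)-6-[(tert-butyldimethylsilyl)oxy]-1-[(tert-butyldiphenylsilyl)oxy]-7-chloro-2,5-dihydroxy-2,6-dimethylheptan-3-one F2. Mesylation and elimination (MsCl, Et3N, then DBU) should give the enone (2S,4E,6R)-6-[(tert-butyldimethylsilyl)oxy]-1-[(tert-butyldiphenylsilyl)oxy]-7-chloro-2-hydroxy-2,6-dimethylhept-4-en-3-one F3. Its tertiary hydroxyl closes onto C6 by acid-mediated 5-endo oxa-Michael addition (CSA, CH2Cl2) to give 14. The C6 epimer (2S,5R)-5-{(2R)-2-[(tert-butyldimethylsilyl)oxy]-1-chloropropan-2-yl}-2-{[(tert-butyldiphenylsilyl)oxy]methyl}-2-methyloxolan-3-one F4 formed beside it is reopened to F3 under the same conditions and recycled.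

Step 16. Bromide may enter at the primary carbon C8 instead of C7, whose cationic character is lowered by the neighbouring ring oxygen; forcing the opening risks partial loss of configuration at C7 through an open cation. The fallback sets out from 21 and returns at 22, making the C7–Br bond by electrophilic bromination instead of nucleophilic opening. Epoxide 21 is isomerised by Meinwald rearrangement (BF3·OEt2, CH2Cl2, −78 °C, hydride shift from C8 to C7) to 2-{(2S,4S,5S)-5-[(E)-2-bromoethenyl]-4-chloro-5-methyloxolan-2-yl}propanal F5. This is brominated at the α-carbon (Br2, dioxane/Et2O, 0 °C) to 2-bromo-2-{(2S,4S,5S)-5-[(E)-2-bromoethenyl]-4-chloro-5-methyloxolan-2-yl}propanal F6. Reduction (NaBH4, CeCl3, MeOH, −78 °C) gives 22 and its C7 epimer (2S)-2-bromo-2-{(2S,4S,5S)-5-[(E)-2-bromoethenyl]-4-chloro-5-methyloxolan-2-yl}propan-1-ol F7, which are separated. Stereospecificity at C7 is given up in exchange for a secure regiochemistry.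

Step 17. The C7 bromine may assist departure of the activated oxygen, after which chloride can open the bridged bromonium ion at C7 and transpose the two halogens; elimination towards C7 is a further loss channel. The fallback sets out from 19 and returns at 23, keeping the chloride on C8 throughout and introducing the bromide last, so that no leaving group ever stands next to the tertiary bromide. Compound 19 is desilylated (HF, MeCN, rt) and chlorohydrin 20 is isolated. Anhydrous HBr (CH2Cl2, 0 °C) then replaces the tertiary hydroxyl through the C7 cation. This should give 23 together with its C7 epimer (2S,3S,5S)-2-[(E)-2-bromoethenyl]-5-[(2R)-2-bromo-1-chloropropan-2-yl]-3-chloro-2-methyloxolane F8, separated by chromatography. Compounds 21 and 22 are bypassed.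

Further compounds
F1 | step 9 | (3S)-4-[(tert-butyldiphenylsilyl)oxy]-3-hydroxy-3-methylbutan-2-one | CC(=O)[C@](C)(CO[Si](c1ccccc1)(c1ccccc1)C(C)(C)C)O
F2 | step 9 | (2S,6R)-6-[(tert-butyldimethylsilyl)oxy]-1-[(tert-butyldiphenylsilyl)oxy]-7-chloro-2,5-dihydroxy-2,6-dimethylheptan-3-one (C5 epimers) | C[C@](O[Si](C)(C)C(C)(C)C)(CCl)C(O)CC(=O)[C@](C)(CO[Si](c1ccccc1)(c1ccccc1)C(C)(C)C)O
F3 | step 9 | (2S,4E,6R)-6-[(tert-butyldimethylsilyl)oxy]-1-[(tert-butyldiphenylsilyl)oxy]-7-chloro-2-hydroxy-2,6-dimethylhept-4-en-3-one | C[C@](O[Si](C)(C)C(C)(C)C)(CCl)/C=C/C(=O)[C@](C)(CO[Si](c1ccccc1)(c1ccccc1)C(C)(C)C)O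
F4 | step 9 | (2S,5R)-5-{(2R)-2-[(tert-butyldimethylsilyl)oxy]-1-chloropropan-2-yl}-2-{[(tert-butyldiphenylsilyl)oxy]methyl}-2-methyloxolan-3-one | C[C@](O[Si](C)(C)C(C)(C)C)(CCl)[C@H]1CC(=O)[C@](C)(CO[Si](c2ccccc2)(c2ccccc2)C(C)(C)C)O1
F5 | step 16 | 2-{(2S,4S,5S)-5-[(E)-2-bromoethenyl]-4-chloro-5-methyloxolan-2-yl}propanal (C2 epimers) | CC(C=O)[C@@H]1C[C@H](Cl)[C@](C)(/C=C/Br)O1
F6 | step 16 | 2-bromo-2-{(2S,4S,5S)-5-[(E)-2-bromoethenyl]-4-chloro-5-methyloxolan-2-yl}propanal (C2 epimers) | CC(Br)(C=O)[C@@H]1C[C@H](Cl)[C@](C)(/C=C/Br)O1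
F7 | step 16 | (2S)-2-bromo-2-{(2S,4S,5S)-5-[(E)-2-bromoethenyl]-4-chloro-5-methyloxolan-2-yl}propan-1-ol | C[C@](Br)(CO)[C@@H]1C[C@H](Cl)[C@](C)(/C=C/Br)O1
F8 | step 17 | (2S,3S,5S)-2-[(E)-2-bromoethenyl]-5-[(2R)-2-bromo-1-chloropropan-2-yl]-3-chloro-2-methyloxolane | C[C@](Br)(CCl)[C@@H]1C[C@H](Cl)[C@](C)(/C=C/Br)O1
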